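**Retrosynthetic overview**
1. Target 23 ⇐ acyl shift (δ-lactone on O13 → γ-lactone on O2) and acetylation of the bridged α-methylene-δ-lactone 21.
2. 21 ⇐ C1–C2 bond: electrochemical, chromium-catalysed macrocyclising allylation of enal 20. This closes the 14-membered ring, and the C13-anchored dihydropyranone relays C13 → C1 → C2.
3. 20 ⇐ ring-closing metathesis and inverting Mitsunobu esterification of anti epoxy alcohol 17 (C11/C12 set by hydroxyl-directed epoxidation from C13).
4. 17 ⇐ C10–C11 B-alkyl Suzuki coupling of the geranyl acetate-derived triene 11 with vinyl iodide 8.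
5. 8 ⇐ (R)-3-hydroxy-γ-butyrolactone 1, the only source of chirality (C13). Ring order: epoxide, dihydropyranone, 14-membered carbocycle, γ-lactone.

Assumption: locants such as C13 follow cembrane numbering of the target (C1/C2 lactone fusion, C11/C12 epoxide, C13 acetoxy carbon, C15–C17 acrylate unit), and 1, 9 and 18 are taken as catalogue compounds.

**Step 1**
Reactants: 1 (R)-3-hydroxy-γ-butyrolactone
Product: 2 (4R)-4-[(tert-butyldiphenylsilyl)oxy]oxolan-2-one
Conditions: TBDPSCl, imidazole, DMF, 0 °C to rt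
Reagents that add atoms: tert-butyl(chloro)diphenylsilane, CC(C)(C)[Si](Cl)(c1ccccc1)c1ccccc1
Why: Imidazole-promoted silyl ether formation protects the secondary alcohol; the bought C13 stereocentre is untouched.

**Step 2**
Reactants: 2 (4R)-4-[(tert-butyldiphenylsilyl)oxy]oxolan-2-one
Product: 3 (4R)-4-[(tert-butyldiphenylsilyl)oxy]oxolan-2-ol (lactol, both anomers)
Conditions: i-Bu2AlH, CH2Cl2, −78 °C; Rochelle salt work-up
Reagents that add atoms: none
Why: Partial lactone reduction with i-Bu2AlH stops at the lactol at −78 °C because the aluminium hemiacetal is stable until work-up.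

**Step 3**
Reactants: 3 (4R)-4-[(tert-butyldiphenylsilyl)oxy]oxolan-2-ol
Product: 4 (2R)-2-[(tert-butyldiphenylsilyl)oxy]pent-4-en-1-ol
Conditions: Ph3PCH3Br, KN(SiMe3)2, THF, 0 °C to rt
Reagents that add atoms: methyltriphenylphosphonium bromide, C[P+](c1ccccc1)(c1ccccc1)c1ccccc1.[Br-]
Why: Wittig methylenation of the open hydroxy-aldehyde form of the lactol installs the terminal alkene (later the metathesis handle at C1); the bulky TBDPS group resists 1,2-silyl migration to the new primary alkoxide.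

**Step 4**
Reactants: 4 (2R)-2-[(tert-butyldiphenylsilyl)oxy]pent-4-en-1-ol
Product: 5 (2R)-2-[(tert-butyldiphenylsilyl)oxy]pent-4-enal
Conditions: Dess–Martin periodinane, CH2Cl2, 0 °C to rt
Reagents that add atoms: none
Why: Dess–Martin oxidation gives the α-silyloxy aldehyde under non-basic conditions, so the stereocentre does not epimerise.

**Step 5**
Reactants: 5 (2R)-2-[(tert-butyldiphenylsilyl)oxy]pent-4-enal
Product: 6 tert-butyl{[(3R)-hex-5-en-1-yn-3-yl]oxy}diphenylsilane
Conditions: dimethyl (1-diazo-2-oxopropyl)phosphonate, K2CO3, MeOH, 0 °C to rt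
Reagents that add atoms: dimethyl (1-diazo-2-oxopropyl)phosphonate, CC(=O)C(=[N+]=[N-])P(=O)(OC)OC
Why: Ohira–Bestmann (Seyferth–Gilbert) homologation turns the aldehyde into the terminal alkyne under conditions mild enough to keep the α-silyloxy stereocentre.

**Step 6**
Reactants: 6 tert-butyl{[(3R)-hex-5-en-1-yn-3-yl]oxy}diphenylsilane
Product: 8 tert-butyl{[(1E,3R)-1-iodo-2-methylhexa-1,5-dien-3-yl]oxy}diphenylsilane, via alkenylalane 7 (not isolated)
Conditions: AlMe3, Cp2ZrCl2 (0.3 equiv), CH2Cl2, 0 °C to rt; then I2, THF, −30 °C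
Reagents that add atoms: trimethylaluminium, C[Al](C)C; iodine, II
Why: Negishi zirconium-catalysed syn-carboalumination places the methyl on the internal and aluminium on the terminal alkyne carbon, and iodinolysis with retention gives the (E)-2-methyl-1-iodoalkene (the future C11=C12) as one isomer.

**Step 7**
Reactants: 9 geranyl acetate
Product: 10 (2E,6E)-3,7-dimethyl-8-oxoocta-2,6-dien-1-yl acetate
Conditions: SeO2 (1.2 equiv), 1,4-dioxane/EtOH, 80 °C
Reagents that add atoms: selenium dioxide, O=[Se]=O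
Why: SeO2 allylic oxidation (ene reaction then [2,3]-shift) is selective for the (E)-methyl group of the terminal trisubstituted alkene and gives the (E)-enal.

**Step 8**
Reactants: 10 (2E,6E)-3,7-dimethyl-8-oxoocta-2,6-dien-1-yl acetate
Product: 11 (2E,6E)-3,7-dimethylnona-2,6,8-trien-1-yl acetate
Conditions: Ph3PCH3Br, KN(SiMe3)2, THF, −78 to 0 °C
Reagents that add atoms: methyltriphenylphosphonium bromide, C[P+](c1ccccc1)(c1ccccc1)c1ccccc1.[Br-]
Why: Wittig methylenation of the aldehyde at low temperature leaves the acetate alone and gives the terminal diene.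

**Step 9**
Reactants: 11 (2E,6E)-3,7-dimethylnona-2,6,8-trien-1-yl acetate; 8 tert-butyl{[(1E,3R)-1-iodo-2-methylhexa-1,5-dien-3-yl]oxy}diphenylsilane
Product: 14 (2E,6E,10E,12R)-12-[(tert-butyldiphenylsilyl)oxy]-3,7,11-trimethylpentadeca-2,6,10,14-tetraen-1-ol, via alkyl-9-BBN borane 12 (not isolated), via coupled acetate 13 (not isolated)
Conditions: 11 (1.15 equiv), 9-BBN (1.1 equiv), THF, 0 °C to rt; then 8, Pd(dppf)Cl2 (5 mol %), AsPh3, 3 M aq NaOH, THF, 60 °C
Reagents that add atoms: none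
Why: 9-BBN hydroborates only the monosubstituted terminal alkene (anti-Markovnikov), B-alkyl Suzuki–Miyaura coupling forms C10–C11 with retention of the E geometry, and the aqueous NaOH of the coupling saponifies the primary acetate.

**Step 10**
Reactants: 14 (2E,6E,10E,12R)-12-[(tert-butyldiphenylsilyl)oxy]-3,7,11-trimethylpentadeca-2,6,10,14-tetraen-1-ol
Product: 15 (2E,6E,10E,12R)-12-[(tert-butyldiphenylsilyl)oxy]-3,7,11-trimethylpentadeca-2,6,10,14-tetraenal
Conditions: MnO2 (20 equiv), CH2Cl2, rt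
Reagents that add atoms: none
Why: MnO2 oxidises the primary allylic alcohol to the (E)-enal (the later electrophile C2) without touching the other groups.

**Step 11**
Reactants: 15 (2E,6E,10E,12R)-12-[(tert-butyldiphenylsilyl)oxy]-3,7,11-trimethylpentadeca-2,6,10,14-tetraenal
Product: 16 (2E,6E,10E,12R)-12-hydroxy-3,7,11-trimethylpentadeca-2,6,10,14-tetraenal
Conditions: n-Bu4NF, AcOH, THF, 0 °C to rt
Reagents that add atoms: none
Why: Fluoride cleaves the silyl ether, and acetic acid buffering keeps the enal from base-induced isomerisation.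

**Step 12**
Reactants: 16 (2E,6E,10E,12R)-12-hydroxy-3,7,11-trimethylpentadeca-2,6,10,14-tetraenal
Product: 17 (2E,6E)-9-{(2R,3R)-3-[(1R)-1-hydroxybut-3-en-1-yl]-3-methyloxiran-2-yl}-3,7-dimethylnona-2,6-dienal
Conditions: VO(acac)2 (5 mol %), t-BuOOH (anhydrous, 1.5 equiv), CH2Cl2, 0 °C to rt
Reagents that add atoms: tert-butyl hydroperoxide, CC(C)(C)OO
Why: Vanadium-catalysed hydroxyl-directed epoxidation is chemoselective for the allylic-alcohol alkene and, because of A(1,2) strain from the C12 methyl, gives the anti (erythro) epoxy alcohol, so the bought C13 centre sets C11 and C12.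

**Step 13**
Reactants: 17 (2E,6E)-9-{(2R,3R)-3-[(1R)-1-hydroxybut-3-en-1-yl]-3-methyloxiran-2-yl}-3,7-dimethylnona-2,6-dienal; 18 2-(chloromethyl)prop-2-enoic acid
Product: 19 (1S)-1-{(2S,3R)-3-[(3E,7E)-3,7-dimethyl-9-oxonona-3,7-dien-1-yl]-2-methyloxiran-2-yl}but-3-en-1-yl 2-(chloromethyl)prop-2-enoate
Conditions: PPh3, DIAD, THF, −20 °C (betaine pre-formed); then 18; then 17, −20 to 0 °C
Reagents that add atoms: none
Why: Mitsunobu esterification goes by SN2 inversion at C13, turning the anti epoxy alcohol into the required syn epoxy ester (13S); pre-forming the betaine keeps free PPh3 away from the allylic chloride.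

**Step 14**
Reactants: 19 (1S)-1-{(2S,3R)-3-[(3E,7E)-3,7-dimethyl-9-oxonona-3,7-dien-1-yl]-2-methyloxiran-2-yl}but-3-en-1-yl 2-(chloromethyl)prop-2-enoate
Product: 20 (6S)-3-(chloromethyl)-6-{(2S,3R)-3-[(3E,7E)-3,7-dimethyl-9-oxonona-3,7-dien-1-yl]-2-methyloxiran-2-yl}-5,6-dihydro-2H-pyran-2-one
Conditions: second-generation Hoveyda–Grubbs catalyst [RuCl2(H2IMes)(=CH-C6H4-2-OiPr)] (5 mol %), toluene (5 mM), 80 °C
Reagents that add atoms: none
Why: Ring-closing metathesis between the terminal alkene and the 1,1-disubstituted acrylate forms the six-membered unsaturated lactone with loss of ethene, while the trisubstituted chain alkenes and the enal are inert.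

**Step 15**
Reactants: 20 (6S)-3-(chloromethyl)-6-{(2S,3R)-3-[(3E,7E)-3,7-dimethyl-9-oxonona-3,7-dien-1-yl]-2-methyloxiran-2-yl}-5,6-dihydro-2H-pyran-2-one
Product: 21 (1R,2S,3E,7E,11R,12S,13S)-11,12-epoxy-2-hydroxycembra-3,7,15(17)-trien-16,13-olide (14-membered carbocycle whose C13–O and C1 are bridged by the α-methylene-δ-lactone)
Conditions: CrCl2 (20 mol %), n-Bu4NPF6 (0.1 M), THF/DMF 4:1, undivided cell, Al anode, Ni-foam cathode, 2 mA, 2.3 F/mol, 20 added over 12 h (final 2 mM), rt; aq. Rochelle salt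
Reagents that add atoms: none
Why: Proposed new method: a chromium-catalysed, cathode-driven Nozaki–Hiyama-type allylation run as a macrocyclisation from a lactone-embedded 2-(alkoxycarbonyl)allyl chloride — divalent chromium (regenerated at the cathode from the trivalent chromium it becomes, at a potential where neither the enal nor the C–Cl bond is reduced directly) converts the allylic chloride into an allylchromium species whose C15=C1 geometry is locked by the dihydropyranone ring, and this adds through its γ-carbon C1 to the tethered enal in a closed chair (Zimmerman–Traxler) transition state with the alkenyl group of the aldehyde equatorial (anti C1/C2, the trans fusion of the later γ-lactone) and on the face of C1 anti to the pseudo-equatorial C13 side chain (axial attack, 4,6-trans on the lactone, hence 1R,2S from 13S), while aluminium ions from the anode take over the alkoxide so chromium turns over and the slow feed keeps the open chain dilute; closest known chemistry is the stoichiometric CrCl2 macrocyclisation of 2-(bromomethyl)acrylates onto aldehydes and the intermolecular electrochemical Nozaki–Hiyama–Kishi coupling, neither shown for an endocyclic allyl halide that relays a ring stereocentre.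

**Step 16**
Reactants: 21 (1R,2S,3E,7E,11R,12S,13S)-11,12-epoxy-2-hydroxycembra-3,7,15(17)-trien-16,13-olide
Product: 23 (1R,2S,3E,7E,11R,12S,13S)-13-acetoxy-11,12-epoxycembra-3,7,15(17)-trien-16,2-olide (CNP0146076.5), via epoxy alcohol 22 (not isolated)
Conditions: DBU (0.2 equiv), CH2Cl2, rt; then Ac2O, Et3N, DMAP (cat.), 0 °C to rt
Reagents that add atoms: acetic anhydride, CC(=O)OC(C)=O
Why: Base-catalysed translactonisation (the C2 hydroxyl attacks the lactone carbonyl; the five-membered γ-lactone is favoured over the bridged δ-lactone) frees the 13-OH, which is then acetylated by DMAP-catalysed acylation without touching any stereocentre.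

**Compound list**
1 | (R)-3-hydroxy-γ-butyrolactone, (4R)-4-hydroxyoxolan-2-one | O=C1C[C@@H](O)CO1 | starting material
2 | (4R)-4-[(tert-butyldiphenylsilyl)oxy]oxolan-2-one | O=C1C[C@@H](O[Si](c2ccccc2)(c2ccccc2)C(C)(C)C)CO1 | intermediate
3 | (4R)-4-[(tert-butyldiphenylsilyl)oxy]oxolan-2-ol (both anomers) | OC1C[C@@H](O[Si](c2ccccc2)(c2ccccc2)C(C)(C)C)CO1 | intermediate
4 | (2R)-2-[(tert-butyldiphenylsilyl)oxy]pent-4-en-1-ol | OC[C@H](O[Si](c1ccccc1)(c1ccccc1)C(C)(C)C)CC=C | intermediate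
5 | (2R)-2-[(tert-butyldiphenylsilyl)oxy]pent-4-enal | O=C[C@H](O[Si](c1ccccc1)(c1ccccc1)C(C)(C)C)CC=C | intermediate
6 | tert-butyl{[(3R)-hex-5-en-1-yn-3-yl]oxy}diphenylsilane | C#C[C@H](O[Si](c1ccccc1)(c1ccccc1)C(C)(C)C)CC=C | intermediate
7 | {(1E,3R)-3-[(tert-butyldiphenylsilyl)oxy]-2-methylhexa-1,5-dien-1-yl}dimethylalane (not isolated) | C[Al](C)/C=C(\C)[C@H](O[Si](c1ccccc1)(c1ccccc1)C(C)(C)C)CC=C | intermediate
8 | tert-butyl{[(1E,3R)-1-iodo-2-methylhexa-1,5-dien-3-yl]oxy}diphenylsilane | I/C=C(\C)[C@H](O[Si](c1ccccc1)(c1ccccc1)C(C)(C)C)CC=C | intermediate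
9 | geranyl acetate, (2E)-3,7-dimethylocta-2,6-dien-1-yl acetate | CC(=O)OC/C=C(\C)CCC=C(C)C | starting material
10 | (2E,6E)-3,7-dimethyl-8-oxoocta-2,6-dien-1-yl acetate | CC(=O)OC/C=C(\C)CC/C=C(\C)C=O | intermediate
11 | (2E,6E)-3,7-dimethylnona-2,6,8-trien-1-yl acetate | CC(=O)OC/C=C(\C)CC/C=C(\C)C=C | intermediate
12 | (2E,6E)-9-(9-borabicyclo[3.3.1]nonan-9-yl)-3,7-dimethylnona-2,6-dien-1-yl acetate (not isolated) | CC(=O)OC/C=C(\C)CC/C=C(\C)CCB1C2CCCC1CCC2 | intermediate
13 | (2E,6E,10E,12R)-12-[(tert-butyldiphenylsilyl)oxy]-3,7,11-trimethylpentadeca-2,6,10,14-tetraen-1-yl acetate (not isolated) | CC(=O)OC/C=C(\C)CC/C=C(\C)CC/C=C(\C)[C@H](O[Si](c1ccccc1)(c1ccccc1)C(C)(C)C)CC=C | intermediate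
14 | (2E,6E,10E,12R)-12-[(tert-butyldiphenylsilyl)oxy]-3,7,11-trimethylpentadeca-2,6,10,14-tetraen-1-ol | OC/C=C(\C)CC/C=C(\C)CC/C=C(\C)[C@H](O[Si](c1ccccc1)(c1ccccc1)C(C)(C)C)CC=C | intermediate
15 | (2E,6E,10E,12R)-12-[(tert-butyldiphenylsilyl)oxy]-3,7,11-trimethylpentadeca-2,6,10,14-tetraenal | O=C/C=C(\C)CC/C=C(\C)CC/C=C(\C)[C@H](O[Si](c1ccccc1)(c1ccccc1)C(C)(C)C)CC=C | intermediate
16 | (2E,6E,10E,12R)-12-hydroxy-3,7,11-trimethylpentadeca-2,6,10,14-tetraenal | O=C/C=C(\C)CC/C=C(\C)CC/C=C(\C)[C@H](O)CC=C | intermediate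
17 | (2E,6E)-9-{(2R,3R)-3-[(1R)-1-hydroxybut-3-en-1-yl]-3-methyloxiran-2-yl}-3,7-dimethylnona-2,6-dienal | O=C/C=C(\C)CC/C=C(\C)CC[C@H]1O[C@]1(C)[C@H](O)CC=C | intermediate
18 | 2-(chloromethyl)prop-2-enoic acid | C=C(CCl)C(=O)O | starting material
19 | (1S)-1-{(2S,3R)-3-[(3E,7E)-3,7-dimethyl-9-oxonona-3,7-dien-1-yl]-2-methyloxiran-2-yl}but-3-en-1-yl 2-(chloromethyl)prop-2-enoate | O=C/C=C(\C)CC/C=C(\C)CC[C@H]1O[C@]1(C)[C@@H](OC(=O)C(=C)CCl)CC=C | intermediate
20 | (6S)-3-(chloromethyl)-6-{(2S,3R)-3-[(3E,7E)-3,7-dimethyl-9-oxonona-3,7-dien-1-yl]-2-methyloxiran-2-yl}-5,6-dihydro-2H-pyran-2-one | O=C/C=C(\C)CC/C=C(\C)CC[C@H]1O[C@]1(C)[C@@H]2CC=C(CCl)C(=O)O2 | intermediate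
21 | (1R,2S,3E,7E,11R,12S,13S)-11,12-epoxy-2-hydroxycembra-3,7,15(17)-trien-16,13-olide | C=C1C(=O)O[C@H]2C[C@H]1[C@@H](O)/C=C(\C)CC/C=C(\C)CC[C@H]3O[C@@]32C | intermediate
22 | (1R,2S,3E,7E,11R,12R,13S)-11,12-epoxy-13-hydroxycembra-3,7,15(17)-trien-16,2-olide (not isolated) | C=C1C(=O)O[C@H]2/C=C(\C)CC/C=C(\C)CC[C@H]3O[C@]3(C)[C@@H](O)C[C@H]12 | intermediate
23 | (1R,2S,3E,7E,11R,12S,13S)-13-acetoxy-11,12-epoxycembra-3,7,15(17)-trien-16,2-olide (CNP0146076.5) | C=C1C(=O)O[C@H]2/C=C(\C)CC/C=C(\C)CC[C@H]3O[C@]3(C)[C@@H](OC(C)=O)C[C@H]12 | target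

**Step count**
Total steps: 16. Longest linear sequence: 14 (steps 1–6 and 9–16, from 1).

**Steps most likely to fail**

Step 15 (the proposed electrochemical macrocyclisation). It may give oligomers, open the epoxide under the aluminium ions, or fail to turn chromium over. The fallback sets out from 20 and comes back at 21 using known chemistry. The allylic chloride is borylated with B2pin2 and Pd2(dba)3 (known for Morita–Baylis–Hillman-type allyl halides) to give the allylboronate (6S)-6-{(2S,3R)-3-[(3E,7E)-3,7-dimethyl-9-oxonona-3,7-dien-1-yl]-2-methyloxiran-2-yl}-3-[(4,4,5,5-tetramethyl-1,3,2-dioxaborolan-2-yl)methyl]-5,6-dihydro-2H-pyran-2-one F1. Heating F1 in toluene at 1 mM effects intramolecular carbonyl allylboration through the same closed chair transition state, without redox chemistry or Lewis acid, to give the pinacol borate of the bridged lactone, (1R,2S,3E,7E,11R,12S,13S)-11,12-epoxy-2-[(4,4,5,5-tetramethyl-1,3,2-dioxaborolan-2-yl)oxy]cembra-3,7,15(17)-trien-16,13-olide F2. Aqueous NaHCO3 hydrolyses F2 to 21. The facial selectivity at C1 rests on the same ring argument in both routes, so this fallback does not cover a wrong C1/C2 outcome.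

Step 13 (Mitsunobu esterification of a hindered epoxy alcohol with an acid that carries an allylic chloride). The fallback sets out from 17 and comes back at 19. Mitsunobu inversion with the more acidic 4-nitrobenzoic acid (PPh3, DIAD) gives (1S)-1-{(2S,3R)-3-[(3E,7E)-3,7-dimethyl-9-oxonona-3,7-dien-1-yl]-2-methyloxiran-2-yl}but-3-en-1-yl 4-nitrobenzoate F3. Brief methanolysis (K2CO3, MeOH, 0 °C) gives the syn epoxy alcohol (2E,6E)-9-{(2R,3R)-3-[(1S)-1-hydroxybut-3-en-1-yl]-3-methyloxiran-2-yl}-3,7-dimethylnona-2,6-dienal F4. Steglich esterification of F4 with 18 (DIC, DMAP, retention) gives 19 with no phosphine near the allylic chloride.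

Step 16 (translactonisation before acetylation). The bridged δ-lactone may rearrange slowly, or the freed epoxy alkoxide may undergo Payne rearrangement. The fallback sets out from 21 and comes back at 22, which is then acetylated as in step 16. The lactone is opened under neutral conditions with Me3SnOH (1,2-dichloroethane, 60 °C) to the seco acid 2-[(1R,2S,3E,7E,11R,12R,13S)-11,12-epoxy-2,13-dihydroxy-4,8,12-trimethylcyclotetradeca-3,7-dien-1-yl]prop-2-enoic acid F5 (cembrane numbering). F5 is closed kinetically onto the nearer C2 hydroxyl (2,4,6-trichlorobenzoyl chloride, Et3N, then DMAP; γ-lactonisation is faster than δ-lactonisation) to give 22.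

**Further compounds**
F1 | step 15 | (6S)-6-{(2S,3R)-3-[(3E,7E)-3,7-dimethyl-9-oxonona-3,7-dien-1-yl]-2-methyloxiran-2-yl}-3-[(4,4,5,5-tetramethyl-1,3,2-dioxaborolan-2-yl)methyl]-5,6-dihydro-2H-pyran-2-one | O=C/C=C(\C)CC/C=C(\C)CC[C@H]1O[C@]1(C)[C@@H]2CC=C(CB3OC(C)(C)C(C)(C)O3)C(=O)O2
F2 | step 15 | (1R,2S,3E,7E,11R,12S,13S)-11,12-epoxy-2-[(4,4,5,5-tetramethyl-1,3,2-dioxaborolan-2-yl)oxy]cembra-3,7,15(17)-trien-16,13-olide | C=C1C(=O)O[C@H]2C[C@H]1[C@@H](OB4OC(C)(C)C(C)(C)O4)/C=C(\C)CC/C=C(\C)CC[C@H]3O[C@@]32C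
F3 | step 13 | (1S)-1-{(2S,3R)-3-[(3E,7E)-3,7-dimethyl-9-oxonona-3,7-dien-1-yl]-2-methyloxiran-2-yl}but-3-en-1-yl 4-nitrobenzoate | O=C/C=C(\C)CC/C=C(\C)CC[C@H]1O[C@]1(C)[C@@H](OC(=O)c2ccc(cc2)[N+](=O)[O-])CC=C
F4 | step 13 | (2E,6E)-9-{(2R,3R)-3-[(1S)-1-hydroxybut-3-en-1-yl]-3-methyloxiran-2-yl}-3,7-dimethylnona-2,6-dienal | O=C/C=C(\C)CC/C=C(\C)CC[C@H]1O[C@]1(C)[C@@H](O)CC=C
F5 | step 16 | 2-[(1R,2S,3E,7E,11R,12R,13S)-11,12-epoxy-2,13-dihydroxy-4,8,12-trimethylcyclotetradeca-3,7-dien-1-yl]prop-2-enoic acid | C=C(C(=O)O)[C@@H]1[C@@H](O)/C=C(\C)CC/C=C(\C)CC[C@H]2O[C@]2(C)[C@@H](O)C1
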